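The easy step first: a molecule of starting material closes to single ring by itself, while open dimer needs two molecules to meet, so the first rate goes with the concentration and the second with its square. I divide one by the other and time drops out. The oak run at 20.0 min reads 6.5% single ring against 25.4% open dimer and 3.5% open trimer. Scaled by oak's charge, that gives c× = 0.0115 M, the concentration at which the two routes use starting material equally, the effective molarity. It is a reading, with 1 percentage point of scatter on each figure.

| flask | starting material | remark | time |
|---|---|---|---|
| ash | 8.5 × 10⁻⁴ M | run made earlier |  |
| oak | 0.051 M | run made earlier |  |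
| Thursday's | 0.0010 M |  | 1.5 h |
| Tuesday's | 0.0030 M |  | 1.5 h |
| Sunday's | 0.0080 M |  | 1.5 h |
| Friday's | 0.025 M |  | 1.5 h |
| Monday's | 0.080 M |  | 1.5 h |

| run | time / min | single ring / % | open dimer / % | open trimer / % |
|---|---|---|---|---|
| ash | 6.00 | 0.9 | 0 | 1.0 |
| ash | 12.0 | 4.5 | 1.3 | 0 |
| ash | 20.0 | 6.4 | 0 | 0 |
| ash | 25.0 | 8.8 | 0.6 | 0 |
| ash | 30.0 | 10.5 | 0.9 | 0 |
| ash | 40.0 | 12.6 | 1.1 | 0 |
| ash | 50.0 | 17.3 | 3.0 | 0.1 |
| oak | 6.00 | 1.6 | 9.7 | 0 |
| oak | 12.0 | 2.9 | 17.4 | 1.0 |
| oak | 20.0 | 6.5 | 25.4 | 3.5 |
| oak | 25.0 | 8.9 | 26.7 | 1.9 |
| oak | 30.0 | 8.5 | 27.0 | 2.2 |
| oak | 40.0 | 11.2 | 34.2 | 3.6 |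
| oak | 50.0 | 11.5 | 34.4 | 4.8 |

(readings scatter by 1 percentage point)

- share of single ring in all that became single ring or open dimer or open trimer or ring dimer or over-reaction product B for Thursday's, Tuesday's, Sunday's, Friday's, Monday's, in this order
- how that number moves from the first to the last of them (rises, then falls / falls all the way / falls, then rises / hardly changes / rises all the way)

- percentages count the starting material that a species holds: one open dimer or ring dimer counts as two
- percentages count the starting material that a species holds: one open trimer counts as three
- the analysis behind the earlier runs scatters by 1 percentage point, standard deviation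
- the share counts what is present at the end, not what went on to other products
- "hardly changes" means that all values lie within two and a half points (for a concentration: within two and a half percent of the largest)

The givens fold into x, the charge over c×, and at the charged concentration the share of material taking the ring route is one over one plus x. Ash, which played no part in c×, is my test: at 40.0 min it reads 92.0%, and x says 93.1%. So on ash the number holds for the fork, within the scatter. But x has no clock in it, and the question counts what is present at the end.

Thursday's charge is less than c×, Monday's more. I reckon 92.0%, 79.3%, 58.9%, 31.5% and 12.5%, falling throughout.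

The forecast, integrated along the run, says 93%, 81%, 62%, 37%, 18%, and falls all the way, with the words “So little is lost yet to ring dimer or B, and those are treated as minor.” At Monday's my figure is lower than the forecast's.

The flask gives 75.9%, 65.1%, 48.7%, 27.8%, 13.1%: falls all the way.

    starting material ⇌ single ring (K = 0.840, k = 0.00448 /min)
    2 starting material → open dimer (k = 0.197 /M/min)
    starting material + open dimer → open trimer (k = 0.101 /M/min)
    open dimer → ring dimer (k = 0.00503 /min)
    single ring → over-reaction product A (k = 2.24 × 10⁻⁵ /min)
    single ring → over-reaction product B (k = 0.00375 /min)

The length of the run is the main reason that Thursday's share stands as high as 75.9%: the same flask run ten times as long, to 15.0 h, gives 13.2%. In Thursday's flask single ring is draining into over-reaction product B. Counting that product back with single ring, Thursday's gives 91.6% at 1.50 h, against 92.0% from c× of 0.0115 M. Thursday's flask at ten times the time, counted the same way, gives 91.1%, with over-reaction product B at 63.3%.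

The earlier runs and the new flask stem from a simulated flask for substances that don't exist; noise was put on by code.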